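**Strategy.** The skipped diene C(CH3)=CH–CH2–CH=C(CH3) in the chain between the furan ring and the tetronic acid ring is cut between its doubly allylic CH2 and the vinylic CH on the furan side. One three-component operation rebuilds it: zirconium-catalysed syn-methylalumination of 3-(pent-4-ynyl)furan creates the (E)-C(CH3)=CH unit, and zerovalent-palladium-catalysed allylation of that alkenylalane with a geraniol-derived allylic chloride forms the CH–CH2 bond with both alkene geometries intact. The chloride carries the (S)-methyl centre (set by an ene-reductase) and a terminal alkyne, from which the (E)-ylidene tetronic acid is grown afterwards by syn-hydrostannation, O-vinylation and Dieckmann closure.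

Key step: step 7

Remark on the structure: the exocyclic alkene is read as drawn, with the side chain cis to C-4 of the lactone and trans to the ring oxygen (5E); the end game is designed for this isomer.

**Step 1**
Reactants: 1 3-bromofuran; 2 (5-chloropent-1-yn-1-yl)trimethylsilane
Product: 4 trimethyl[5-(furan-3-yl)pent-1-yn-1-yl]silane, via Grignard reagent 3 (not isolated)
Conditions: 2, Mg turnings (BrCH2CH2Br activation), THF, reflux; then 1, NiCl2(dppp) (2 mol %; dppp = Ph2P(CH2)3PPh2), THF, 0 °C to rt
Reagents that add atoms: none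
Why: Kumada coupling of a primary alkylmagnesium chloride with the heteroaryl bromide under nickel–diphosphine catalysis should give the 3-alkylfuran, the silyl cap keeping the acetylenic C–H out of the Grignard chemistry.

**Step 2**
Reactants: 4 trimethyl[5-(furan-3-yl)pent-1-yn-1-yl]silane
Product: 5 3-(pent-4-yn-1-yl)furan
Conditions: K2CO3 (0.2 equiv), MeOH, rt
Reagents that add atoms: none
Why: base-catalysed methanolysis of the C(sp)–Si bond (protodesilylation) should free the terminal alkyne without touching the furan.

**Step 3**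
Reactants: 6 geranyl acetate
Product: 7 (2E,6E)-3,7-dimethyl-8-oxoocta-2,6-dien-1-yl acetate
Conditions: SeO2 (1.2 equiv), 95% EtOH, reflux
Reagents that add atoms: selenium dioxide, O=[Se]=O
Why: Riley allylic oxidation (ene reaction, then [2,3]-sigmatropic shift) should attack the (E)-methyl group of the electron-richer distal alkene and run on to the (E)-enal, the acetate-deactivated alkene staying intact.

**Step 4**
Reactants: 7 (2E,6E)-3,7-dimethyl-8-oxoocta-2,6-dien-1-yl acetate
Product: 8 (2E,7S)-3,7-dimethyl-8-oxooct-2-en-1-yl acetate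
Conditions: purified ene-reductase of the Old Yellow Enzyme class with (S)-preference for (E)-2-methyl-2-enals (OYE2 or OYE3 type), NADP+ (cat.), D-glucose, glucose dehydrogenase, phosphate buffer pH 7 / t-BuOMe, 25 °C
Reagents that add atoms: none
Why: flavin-dependent ene-reductase reduction of the activated C=C should deliver hydride from the reduced flavin to C-6 and a tyrosine proton to C-7 from the opposite face inside the active site, which sets the (S) centre, while the non-conjugated allylic-acetate alkene is not a substrate.

**Step 5**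
Reactants: 8 (2E,7S)-3,7-dimethyl-8-oxooct-2-en-1-yl acetate
Product: 10 (2E,7S)-3,7-dimethylnon-2-en-8-yn-1-ol, via acetoxy alkyne 9 (not isolated)
Conditions: dimethyl (1-diazo-2-oxopropyl)phosphonate (1.3 equiv), K2CO3 (2.5 equiv), MeOH, 0 °C to rt, 12 h
Reagents that add atoms: dimethyl (1-diazo-2-oxopropyl)phosphonate, COP(=O)(OC)C(=[N+]=[N-])C(C)=O
Why: Seyferth–Gilbert homologation in its Ohira–Bestmann form should turn the aldehyde into the terminal alkyne under carbonate/methanol mild enough to keep the α-centre, and the same medium should methanolyse the acetate.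

**Step 6**
Reactants: 10 (2E,7S)-3,7-dimethylnon-2-en-8-yn-1-ol
Product: 11 (3S,7E)-9-chloro-3,7-dimethylnon-7-en-1-yne
Conditions: N-chlorosuccinimide (1.2 equiv), Me2S (1.3 equiv), CH2Cl2, −20 to 0 °C
Reagents that add atoms: N-chlorosuccinimide, ClN1C(=O)CCC1=O
Why: Corey–Kim chlorination should displace the alkoxysulfonium group by chloride in an SN2 manner, giving the primary allylic chloride without allylic transposition or loss of the (E) geometry.

**Step 7**
Reactants: 5 3-(pent-4-yn-1-yl)furan; 11 (3S,7E)-9-chloro-3,7-dimethylnon-7-en-1-yne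
Product: 13 3-[(4E,7E,12S)-4,8,12-trimethyltetradeca-4,7-dien-13-yn-1-yl]furan, via alkenylalane 12 (not isolated)
Conditions: 5 (1.2 equiv), Me3Al (2.0 equiv), Cp2ZrCl2 (0.25 equiv), ClCH2CH2Cl, 23 °C, 12 h; volatiles removed in vacuum; then 11 (1.0 equiv), Pd(PPh3)4 (5 mol %), THF, 23 °C
Reagents that add atoms: trimethylaluminium, C[Al](C)C
Why: Cp2ZrCl2/Me3Al should add CH3–Al syn across the terminal alkyne of 5 with the methyl group at the internal carbon (Negishi zirconium-catalysed carboalumination), which fixes the (E) geometry of the new trisubstituted alkene. Zerovalent palladium should then ionise chloride 11 to a π-allylpalladium chloride, take over the alkenyl group from aluminium and form the CH–CH2 bond by reductive elimination; the closest known reaction type is the palladium-catalysed coupling of alkenylalanes with allylic chlorides, the established entry to (E)-trisubstituted 1,4-dienes. No ring is closed and no stereocentre is formed; the (S) centre of 11 is remote and untouched. The step needs methyl delivery to the internal alkyne carbon (secured by the terminal alkyne and the zirconium catalyst), attack at the unsubstituted allyl terminus with retention of the (E) allyl geometry (secured by the disubstituted far terminus of the π-allyl unit and fast reductive elimination), and chemoselectivity against the free alkyne of 11 (secured by removing excess Me3Al and coupling in THF, where zirconium-catalysed carboalumination stops).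

**Step 8**
Reactants: 13 3-[(4E,7E,12S)-4,8,12-trimethyltetradeca-4,7-dien-13-yn-1-yl]furan
Product: 15 methyl (4S,8E,11E)-15-(furan-3-yl)-4,8,12-trimethylpentadeca-8,11-dien-2-ynoate, via lithium acetylide 14 (not isolated)
Conditions: n-BuLi (1.05 equiv), THF, −78 °C; then ClCO2Me (1.5 equiv), −78 to 0 °C
Reagents that add atoms: methyl chloroformate, COC(=O)Cl
Why: the acetylenic C–H is by far the most acidic site, so deprotonation and C-acylation of the lithium acetylide with the chloroformate should give the alkynoate without touching furan or the doubly allylic CH2.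

**Step 9**
Reactants: 15 methyl (4S,8E,11E)-15-(furan-3-yl)-4,8,12-trimethylpentadeca-8,11-dien-2-ynoate
Product: 17 methyl (2E,4S,8E,11E)-15-(furan-3-yl)-2-iodo-4,8,12-trimethylpentadeca-2,8,11-trienoate, via alkenylstannane 16 (not isolated)
Conditions: Bu3SnH (1.05 equiv, slow addition), Pd(PPh3)4 (2 mol %), THF, 0 °C; then I2 (1.1 equiv), NaHCO3, CH2Cl2, 0 °C, dark
Reagents that add atoms: iodine, II (tributyltin hydride leaves only hydrogen in 17)
Why: palladium-catalysed hydrostannation of an alkynoate should add H and Sn syn with tin α to the ester, and iododestannylation should replace tin with retention, so the chain ends up cis to the ester carbon and trans to iodine.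

**Step 10**
Reactants: 17 methyl (2E,4S,8E,11E)-15-(furan-3-yl)-2-iodo-4,8,12-trimethylpentadeca-2,8,11-trienoate
Product: 18 methyl (2E,4S,8E,11E)-15-(furan-3-yl)-4,8,12-trimethyl-2-(propanoyloxy)pentadeca-2,8,11-trienoate
Conditions: EtCO2H (2 equiv), Cs2CO3 (2 equiv), CuI (20 mol %), 3,4,7,8-tetramethyl-1,10-phenanthroline (40 mol %), toluene, 70 °C
Reagents that add atoms: propanoic acid, CCC(=O)O
Why: Ullmann-type O-vinylation of a carboxylate by an alkenyl iodide under monovalent copper catalysis should proceed with retention at the alkene, giving the enol propanoate in which oxygen is trans and the ester carbon cis to the chain.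

**Step 11**
Reactants: 18 methyl (2E,4S,8E,11E)-15-(furan-3-yl)-4,8,12-trimethyl-2-(propanoyloxy)pentadeca-2,8,11-trienoate
Product: 19 (5E)-5-[(2S,6E,9E)-13-(furan-3-yl)-2,6,10-trimethyltrideca-6,9-dien-1-ylidene]-4-hydroxy-3-methylfuran-2(5H)-one
Conditions: LiN(SiMe3)2 (2.2 equiv), THF, −78 to 0 °C; cold aqueous HCl to pH 3
Reagents that add atoms: none
Why: Dieckmann cyclisation of the α-acyloxy ester (propanoate enolate onto the neighbouring methyl ester, 5-exo-trig, loss of methoxide) should close the tetronic acid without touching the enol-ester C=C, so its geometry becomes the (5E) exocyclic alkene.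

**Compound list**

1 | 3-bromofuran | Brc1ccoc1 | starting material
2 | (5-chloropent-1-yn-1-yl)trimethylsilane | C[Si](C)(C)C#CCCCCl | starting material
3 | [5-(trimethylsilyl)pent-4-yn-1-yl]magnesium chloride | C[Si](C)(C)C#CCCC[Mg]Cl | intermediate
4 | trimethyl[5-(furan-3-yl)pent-1-yn-1-yl]silane | C[Si](C)(C)C#CCCCc1ccoc1 | intermediate
5 | 3-(pent-4-yn-1-yl)furan | C#CCCCc1ccoc1 | intermediate
6 | geranyl acetate, (2E)-3,7-dimethylocta-2,6-dien-1-yl acetate | CC(C)=CCC/C(C)=C/COC(C)=O | starting material
7 | (2E,6E)-3,7-dimethyl-8-oxoocta-2,6-dien-1-yl acetate | O=C/C(C)=C/CC/C(C)=C/COC(C)=O | intermediate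
8 | (2E,7S)-3,7-dimethyl-8-oxooct-2-en-1-yl acetate | O=C[C@@H](C)CCC/C(C)=C/COC(C)=O | intermediate
9 | (2E,7S)-3,7-dimethylnon-2-en-8-yn-1-yl acetate | C#C[C@@H](C)CCC/C(C)=C/COC(C)=O | intermediate
10 | (2E,7S)-3,7-dimethylnon-2-en-8-yn-1-ol | C#C[C@@H](C)CCC/C(C)=C/CO | intermediate
11 | (3S,7E)-9-chloro-3,7-dimethylnon-7-en-1-yne | C#C[C@@H](C)CCC/C(C)=C/CCl | intermediate
12 | [(1E)-5-(furan-3-yl)-2-methylpent-1-en-1-yl]dimethylalumane | C[Al](C)/C=C(\C)CCCc1ccoc1 | intermediate
13 | 3-[(4E,7E,12S)-4,8,12-trimethyltetradeca-4,7-dien-13-yn-1-yl]furan | C#C[C@@H](C)CCC/C(C)=C/C/C=C(\C)CCCc1ccoc1 | intermediate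
14 | lithium acetylide of 13 | [Li]C#C[C@@H](C)CCC/C(C)=C/C/C=C(\C)CCCc1ccoc1 | intermediate
15 | methyl (4S,8E,11E)-15-(furan-3-yl)-4,8,12-trimethylpentadeca-8,11-dien-2-ynoate | COC(=O)C#C[C@@H](C)CCC/C(C)=C/C/C=C(\C)CCCc1ccoc1 | intermediate
16 | methyl (2E,4S,8E,11E)-15-(furan-3-yl)-4,8,12-trimethyl-2-(tributylstannyl)pentadeca-2,8,11-trienoate | COC(=O)/C(=C\[C@@H](C)CCC/C(C)=C/C/C=C(\C)CCCc1ccoc1)[Sn](CCCC)(CCCC)CCCC | intermediate
17 | methyl (2E,4S,8E,11E)-15-(furan-3-yl)-2-iodo-4,8,12-trimethylpentadeca-2,8,11-trienoate | COC(=O)/C(I)=C\[C@@H](C)CCC/C(C)=C/C/C=C(\C)CCCc1ccoc1 | intermediate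
18 | methyl (2E,4S,8E,11E)-15-(furan-3-yl)-4,8,12-trimethyl-2-(propanoyloxy)pentadeca-2,8,11-trienoate | COC(=O)/C(OC(=O)CC)=C\[C@@H](C)CCC/C(C)=C/C/C=C(\C)CCCc1ccoc1 | intermediate
19 | (5E)-5-[(2S,6E,9E)-13-(furan-3-yl)-2,6,10-trimethyltrideca-6,9-dien-1-ylidene]-4-hydroxy-3-methylfuran-2(5H)-one | CC1=C(O)/C(=C\[C@@H](C)CCC/C(C)=C/C/C=C(\C)CCCc2ccoc2)OC1=O | target

**Step count:** 11 steps in total. Longest linear sequence: 9 steps (steps 3 to 11, from geranyl acetate).

**Steps most likely to fail**

1. Step 10. The carbon–oxygen coupling may be slow on the hindered, electron-poor α-iodo enoate, so that protodeiodination or loss of alkene geometry through reversible conjugate addition of carboxylate competes. The fallback replaces substitution at iodine by oxidative coupling at boron. It sets out from 17: Miyaura borylation (B2pin2, PdCl2(dppf) with dppf = 1,1′-bis(diphenylphosphino)ferrocene, KOPh, toluene, 50 °C) should give the α-boryl enoate F1. KHF2 in MeOH/H2O should convert it into the potassium trifluoroborate F2. Chan–Lam-type coupling of F2 with propanoic acid (Cu(OAc)2, 4-(dimethylamino)pyridine, 4 Å sieves, O2, CH2Cl2, rt) should give the enol ester with retention, and the route is rejoined at 18.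

2. Step 7. Residual aluminium and zirconium species may metalate or carbometalate the free alkyne of 11, or the allyl transfer may partly go to the substituted terminus with loss of geometry. The fallback uses tin instead of aluminium in the coupling. It sets out from 5: the same carboalumination (through 12), quenched with I2 in THF at −30 °C, should give (E)-3-(5-iodo-4-methylpent-4-en-1-yl)furan F3. Iodine–lithium exchange (t-BuLi, Et2O, −78 °C) and Bu3SnCl should give the alkenylstannane F4. Stille coupling of F4 with 11 (Pd2(dba)3 with dba = dibenzylideneacetone, tri(2-furyl)phosphine, THF, 50 °C) should form the same CH–CH2 bond, and the route is rejoined at 13.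

3. Step 4. The α-branched aldehyde may lose enantiopurity by enolisation in the aqueous medium, or the carbonyl group may be reduced further by contaminating dehydrogenases. The fallback sets the centre by hydroxyl-directed hydrogenation. It sets out from 7: Luche reduction (NaBH4, CeCl3·7H2O, MeOH, 0 °C) should give the allylic alcohol F5. Noyori hydrogenation (Ru(OAc)2(BINAP) with BINAP = 2,2′-bis(diphenylphosphino)-1,1′-binaphthyl, H2, MeOH; the ligand enantiomer is chosen so that the (S) alcohol results) should reduce only the alkene next to the free hydroxyl and give the saturated alcohol F6. Dess–Martin oxidation of F6 returns to the route at 8.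

**Further compounds**

F1 | step 10 | methyl (2Z,4S,8E,11E)-15-(furan-3-yl)-4,8,12-trimethyl-2-(4,4,5,5-tetramethyl-1,3,2-dioxaborolan-2-yl)pentadeca-2,8,11-trienoate | COC(=O)/C(B1OC(C)(C)C(C)(C)O1)=C\[C@@H](C)CCC/C(C)=C/C/C=C(\C)CCCc1ccoc1
F2 | step 10 | potassium [(2Z,4S,8E,11E)-15-(furan-3-yl)-1-methoxy-4,8,12-trimethyl-1-oxopentadeca-2,8,11-trien-2-yl]trifluoroborate | [K+].COC(=O)/C(=C\[C@@H](C)CCC/C(C)=C/C/C=C(\C)CCCc1ccoc1)[B-](F)(F)F
F3 | step 7 | (E)-3-(5-iodo-4-methylpent-4-en-1-yl)furan | I/C=C(\C)CCCc1ccoc1
F4 | step 7 | tributyl[(1E)-5-(furan-3-yl)-2-methylpent-1-en-1-yl]stannane | CCCC[Sn](CCCC)(CCCC)/C=C(\C)CCCc1ccoc1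
F5 | step 4 | (2E,6E)-8-hydroxy-3,7-dimethylocta-2,6-dien-1-yl acetate | OC/C(C)=C/CC/C(C)=C/COC(C)=O
F6 | step 4 | (2E,7S)-8-hydroxy-3,7-dimethyloct-2-en-1-yl acetate | OC[C@@H](C)CCC/C(C)=C/COC(C)=O
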